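**Retrosynthetic overview** (longipinane numbering: C-1 ketone, C-2=C-3(Me), bridgeheads C-4 and C-11, cyclobutane carbons C-5 and C-10(Me), C-6 gem-dimethyl carbon, C-7 methacrylate carbon, C-8, C-9 isobutyrate carbon)
1. Both esters and both carbinol centres are installed last, from tricyclic keto ketal 14, by two CBS reductions and two acylations.
2. Key disconnection: the C-6–C-7 bond (seven-membered ring) and the C-4–C-10 bond (cyclobutane) are cut together, and C-7 is re-tied to C-10 as a temporary cyclobutanone; this leads to the monocyclic silyl dienol ether 13 with a tertiary N-phthalimidoyl oxalate at C-6.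
3. Enabling feature: C-7 lies 1,4 to C-10, so a C-7/C-8/C-9/C-10 cyclobutanone can be drawn. C-6 is three bonds from C-10, so its radical reaches the C-7 carbonyl 5-exo and ring-expands it. C-10 is 1,3 to C-4, the γ-carbon of the cyclohexenone ring and the terminus of its dienol ether.
4. 13 comes from (+)-3-carene by allylic oxidation, hydrative opening of the cyclopropane, a temporary cis-fused δ-lactone (sets the cis relation of the two side chains), dienol silylation and a ketene/ketene-acetal [2+2].
5. Ring order: cyclohexenone (from carene) → temporary lactone → temporary cyclobutanone → seven-membered ring and cyclobutane in one step.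

Key step: step 8

Remark: the methyl-bearing side-chain carbon (future C-10) is carried as a mixture of epimers in 5–13 and in F1–F6, because it becomes a planar radical in step 8.

**Step 1**
Reactants: 1 (+)-3-carene
Product: 2 (1R,6S)-4,7,7-trimethylbicyclo[4.1.0]hept-3-en-2-one (car-3-en-5-one)
Conditions: t-BuOOH (70 % aq, 5 equiv), Rh2(cap)4 (cap = caprolactamate, 0.5 mol %), K2CO3, CH2Cl2, 25 °C
Reagents that add atoms: tert-butyl hydroperoxide, CC(C)(C)OO
Why: Dirhodium-catalysed allylic oxidation should convert the ring CH2 next to the unsubstituted alkene carbon into the enone carbonyl in preference to the CH2 beside the methyl-bearing carbon; the two cyclopropane stereocentres are not touched.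

**Step 2**
Reactants: 2 car-3-en-5-one
Product: 3 (5S)-5-(2-hydroxypropan-2-yl)-3-methylcyclohex-2-en-1-one
Conditions: HClO4 (0.5 M aq), THF, 45 °C
Reagents that add atoms: water, O
Why: Acid-catalysed homoconjugate (Markovnikov) hydration of the cyclopropyl ketone should cleave the exocyclic cyclopropane bond that overlaps the carbonyl and trap the tertiary cation with water; the ring stereocentre is retained.

**Step 3**
Reactants: 3 hydroxy enone; 4 2-bromopropanoyl bromide (racemic)
Product: 5 2-[(1S)-3-methyl-5-oxocyclohex-3-en-1-yl]propan-2-yl 2-bromopropanoate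
Conditions: pyridine, DMAP (cat.), CH2Cl2, 0 → 25 °C
Reagents that add atoms: none
Why: DMAP-catalysed acylation of the tertiary alcohol by the reactive acid bromide; no stereocentre on the ring is affected.

**Step 4**
Reactants: 5 bromo ester
Product: 6 (4aR,8aS)-1,1,4,7-tetramethyl-4,4a,8,8a-tetrahydro-1H-isochromene-3,5-dione (cis-fused δ-lactone, C-4 epimers)
Conditions: LiN(SiMe3)2 (1.05 equiv), THF, −78 → −20 °C
Reagents that add atoms: none
Why: Intramolecular enolate alkylation (6-exo-tet): the kinetic α′-dienolate displaces the secondary bromide held on the ester tether, and axial attack with the tether equatorial should give the cis ring fusion, so the new C–C bond at C-4a is cis to the C-8a–CMe2 bond.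

**Step 5**
Reactants: 6 cis-lactone
Product: 7 (4aR,8aS)-5-(triisopropylsilyloxy) 5,7-diene of lactone 6 (linear silyl dienol ether)
Conditions: i-Pr3SiOTf, Et3N, CH2Cl2, −78 → 0 °C
Reagents that add atoms: triisopropylsilyl trifluoromethanesulfonate, CC(C)[Si](OS(=O)(=O)C(F)(F)F)(C(C)C)C(C)C
Why: Soft enolization with silyl triflate and amine; the α′ position is now a hindered ring-fusion CH, so loss of a γ-CH2 proton should give the linearly conjugated endocyclic dienol ether, and the ring-fusion stereocentres are then no longer epimerizable.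

**Step 6**
Reactants: 7 silyl dienol ether lactone
Product: 8 lithium 2-[(1R,6S)-6-(2-hydroxypropan-2-yl)-4-methyl-2-(triisopropylsilyloxy)cyclohexa-2,4-dien-1-yl]propanoate
Conditions: LiOH·H2O (1.05 equiv), THF/H2O, 0 °C; freeze-drying
Reagents that add atoms: lithium hydroxide, [Li+].[OH-]
Why: Saponification of the δ-lactone; isolation as the lithium salt should prevent relactonization and protodesilylation, and no stereocentre is touched.

**Step 7**
Reactants: 8 lithium carboxylate; 9 1,1-diethoxyethene
Product: 13 cyclobutanone N-phthalimidoyl oxalate (key precursor), via bis-acyl chloride 10 (not isolated), via oxalate acid chloride 11 (not isolated), via ketene 12 (not isolated)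
Conditions: (COCl)2 (2.2 equiv), DMF (cat.), 2,6-lutidine, CH2Cl2, −20 °C; N-hydroxyphthalimide (1.0 equiv), −40 °C; then 9 (3 equiv), Et3N, 0 → 25 °C
Reagents that add atoms: oxalyl chloride, O=C(Cl)C(=O)Cl; N-hydroxyphthalimide, O=C1c2ccccc2C(=O)N1O
Why: Acid chloride and chlorooxalate formation, selective capping of the more electrophilic chlorooxalate, then dehydrochlorination to the ketene and its [2+2] cycloaddition with the ketene acetal (ketene carbonyl carbon to CH2, ketene terminus to the acetal carbon); the new quaternary centre forms as a mixture that converges in step 8.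

**Step 8**
Reactants: 13 cyclobutanone N-phthalimidoyl oxalate
Product: 14 (4R,5S,10R,11R)-9,9-diethoxylongipin-2-ene-1,7-dione
Conditions: fac-Ir(ppy)3 (1 mol %), MeCN/CH2Cl2 (0.005 M), 450 nm LEDs, 25 °C, argon; aq. NaHCO3 work-up
Reagents that add atoms: none
Why: Proposed new method: the excited fac-Ir(ppy)3 transfers one electron to the N-phthalimidoyl oxalate, which loses phthalimide anion and two CO2 to give the tertiary C-6 radical; this adds 5-exo to the cyclobutanone carbonyl (future C-7), the strained alkoxy radical undergoes β-scission of its bond to the methyl-bearing ring carbon (Dowd–Beckwith ring expansion), which makes the C-6–C-7 bond, the cycloheptanone and a tertiary radical at C-10, and that radical adds 4-exo to the dienol ether terminus C-4, after which the α-silyloxyallyl radical is oxidized by the tetravalent iridium complex and desilylated to the enone. The closest known reactions are the radical ring expansion of 2-(3-haloalkyl)cyclobutanones to cycloheptanones and the photoredox alkylation of silyl enol ethers by radicals from redox-active esters; interception of the ring-expanded radical by a dienol ether in a 4-exo mode is the new element. The seven-membered ring closes by 5-exo-trig addition followed by fragmentation (net three-atom enlargement of the cyclobutanone), the cyclobutane by 4-exo-trig attack on the diene terminus. C-4 and C-10 are controlled by the cis relation of the two side chains fixed in lactone 6 (C-5 and C-11 are carried through unchanged): after ring expansion the C-10 radical can reach C-4 only on the face syn to C-6, so only one diastereomer of the bridged skeleton can form. The step needs β-scission toward the tertiary carbon rather than the CH2, and attack on C-4 rather than on the methyl-bearing C-3; the first is secured by radical stability and strain release, the second by the oxygen-stabilized allyl radical that forms only on terminal attack and is oxidized irreversibly.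

**Step 9**
Reactants: 14 tricyclic keto ketal
Product: 15 (4R,5S,7R,10R,11R)-9,9-diethoxy-7-hydroxylongipin-2-en-1-one
Conditions: (S)-Me-CBS [(S)-1-methyl-3,3-diphenyltetrahydro-1H,3H-pyrrolo[1,2-c][1,3,2]oxazaborole, 20 mol %], BH3·SMe2, toluene, −40 °C; MeOH
Reagents that add atoms: none
Why: Corey–Bakshi–Shibata reduction; with quaternary C-6 as the large and C-8 as the small group, the (S)-catalyst should give the (7R)-alcohol, and the saturated cycloheptanone is expected to react before the hindered conjugated ketone.

**Step 10**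
Reactants: 15 C-7 alcohol; 16 methacryloyl chloride
Product: 17 (4R,5S,7R,10R,11R)-9,9-diethoxy-1-oxolongipin-2-en-7-yl 2-methylprop-2-enoate
Conditions: Et3N, DMAP (cat.), CH2Cl2, 0 °C
Reagents that add atoms: none
Why: DMAP-catalysed acylation of the secondary alcohol; no stereocentre is affected.

**Step 11**
Reactants: 17 methacrylate ketal
Product: 18 (4R,5S,7R,10R,11R)-1,9-dioxolongipin-2-en-7-yl 2-methylprop-2-enoate
Conditions: PPTS, acetone/H2O, 45 °C
Reagents that add atoms: water, O
Why: Mild acid hydrolysis of the diethyl ketal; the ester and the enone should survive, and no stereocentre is affected.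

**Step 12**
Reactants: 18 keto methacrylate
Product: 19 (4R,5S,7R,9R,10R,11R)-9-hydroxy-1-oxolongipin-2-en-7-yl 2-methylprop-2-enoate
Conditions: (S)-Me-CBS (20 mol %), BH3·SMe2, toluene, −40 °C; MeOH
Reagents that add atoms: none
Why: Corey–Bakshi–Shibata reduction; with quaternary C-10 as the large and C-8 as the small group, the (S)-catalyst should give the (9R)-alcohol, anti to the C-7 ester.

**Step 13**
Reactants: 19 C-9 alcohol; 20 2-methylpropanoyl chloride
Product: 21 (4R,5S,7R,9R,10R,11R)-9-(2-methylpropanoyloxy)-1-oxolongipin-2-en-7-yl 2-methylprop-2-enoate (target)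
Conditions: pyridine, DMAP (cat.), CH2Cl2, 0 → 25 °C
Reagents that add atoms: none
Why: DMAP-catalysed acylation of the remaining secondary alcohol completes the target; no stereocentre is affected.

**Compound list**
1 | (+)-3-carene, (1S,6R)-3,7,7-trimethylbicyclo[4.1.0]hept-3-ene | CC1=CC[C@@H]2[C@H](C1)C2(C)C | starting material
2 | (1R,6S)-4,7,7-trimethylbicyclo[4.1.0]hept-3-en-2-one (car-3-en-5-one) | O=C1C=C(C)C[C@H]2[C@@H]1C2(C)C | intermediate
3 | (5S)-5-(2-hydroxypropan-2-yl)-3-methylcyclohex-2-en-1-one | O=C1C=C(C)C[C@@H](C1)C(C)(C)O | intermediate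
4 | 2-bromopropanoyl bromide (racemic) | CC(Br)C(=O)Br | starting material
5 | 2-[(1S)-3-methyl-5-oxocyclohex-3-en-1-yl]propan-2-yl 2-bromopropanoate | O=C1C=C(C)C[C@@H](C1)C(C)(C)OC(=O)C(C)Br | intermediate
6 | (4aR,8aS)-1,1,4,7-tetramethyl-4,4a,8,8a-tetrahydro-1H-isochromene-3,5-dione (cis-fused, C-4 epimers) | O=C1C=C(C)C[C@H]2[C@@H]1C(C)C(=O)OC2(C)C | intermediate
7 | (4aR,8aS)-5-(triisopropylsilyloxy) 5,7-diene of lactone 6 | CC(C)[Si](OC1=CC(C)=C[C@H]2[C@@H]1C(C)C(=O)OC2(C)C)(C(C)C)C(C)C | intermediate
8 | lithium 2-[(1R,6S)-6-(2-hydroxypropan-2-yl)-4-methyl-2-(triisopropylsilyloxy)cyclohexa-2,4-dien-1-yl]propanoate | CC(C)[Si](OC1=CC(C)=C[C@@H]([C@@H]1C(C)C(=O)[O-])C(C)(C)O)(C(C)C)C(C)C.[Li+] | intermediate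
9 | 1,1-diethoxyethene | C=C(OCC)OCC | starting material
10 | bis-acyl chloride of 8 (propanoyl chloride and chlorooxalate of the tertiary alcohol) | CC(C)[Si](OC1=CC(C)=C[C@@H]([C@@H]1C(C)C(Cl)=O)C(C)(C)OC(=O)C(Cl)=O)(C(C)C)C(C)C | intermediate
11 | propanoyl chloride carrying the N-phthalimidoyl oxalate | CC(C)[Si](OC1=CC(C)=C[C@@H]([C@@H]1C(C)C(Cl)=O)C(C)(C)OC(=O)C(=O)ON2C(=O)c3ccccc3C2=O)(C(C)C)C(C)C | intermediate
12 | methyl(cyclohexadienyl)ketene carrying the N-phthalimidoyl oxalate | CC(C)[Si](OC1=CC(C)=C[C@@H]([C@@H]1C(C)=C=O)C(C)(C)OC(=O)C(=O)ON2C(=O)c3ccccc3C2=O)(C(C)C)C(C)C | intermediate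
13 | 2-[(1S,6R)-6-(2,2-diethoxy-1-methyl-4-oxocyclobutyl)-3-methyl-5-(triisopropylsilyloxy)cyclohexa-2,4-dien-1-yl]propan-2-yl 1,3-dioxoisoindolin-2-yl oxalate | CC(C)[Si](OC1=CC(C)=C[C@@H]([C@@H]1C2(C)C(=O)CC2(OCC)OCC)C(C)(C)OC(=O)C(=O)ON3C(=O)c4ccccc4C3=O)(C(C)C)C(C)C | intermediate
14 | (4R,5S,10R,11R)-9,9-diethoxylongipin-2-ene-1,7-dione | O=C1CC(OCC)(OCC)[C@@]2(C)[C@@H]3C(=O)C=C(C)[C@H]2[C@@H]3C1(C)C | intermediate
15 | (4R,5S,7R,10R,11R)-9,9-diethoxy-7-hydroxylongipin-2-en-1-one | O[C@@H]1CC(OCC)(OCC)[C@@]2(C)[C@@H]3C(=O)C=C(C)[C@H]2[C@@H]3C1(C)C | intermediate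
16 | methacryloyl chloride | C=C(C)C(Cl)=O | starting material
17 | (4R,5S,7R,10R,11R)-9,9-diethoxy-1-oxolongipin-2-en-7-yl 2-methylprop-2-enoate | C=C(C)C(=O)O[C@@H]1CC(OCC)(OCC)[C@@]2(C)[C@@H]3C(=O)C=C(C)[C@H]2[C@@H]3C1(C)C | intermediate
18 | (4R,5S,7R,10R,11R)-1,9-dioxolongipin-2-en-7-yl 2-methylprop-2-enoate | C=C(C)C(=O)O[C@@H]1CC(=O)[C@@]2(C)[C@@H]3C(=O)C=C(C)[C@H]2[C@@H]3C1(C)C | intermediate
19 | (4R,5S,7R,9R,10R,11R)-9-hydroxy-1-oxolongipin-2-en-7-yl 2-methylprop-2-enoate | C=C(C)C(=O)O[C@@H]1C[C@@H](O)[C@@]2(C)[C@@H]3C(=O)C=C(C)[C@H]2[C@@H]3C1(C)C | intermediate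
20 | 2-methylpropanoyl chloride | CC(C)C(Cl)=O | starting material
21 | (4R,5S,7R,9R,10R,11R)-9-(2-methylpropanoyloxy)-1-oxolongipin-2-en-7-yl 2-methylprop-2-enoate | C=C(C)C(=O)O[C@@H]1C[C@@H](OC(=O)C(C)C)[C@@]2(C)[C@@H]3C(=O)C=C(C)[C@H]2[C@@H]3C1(C)C | target

Total step count: 13. Longest linear sequence: 13 steps (1 → 21).

**Steps most likely to fail**

Step 8 (proposed new method). The ring-expanded tertiary radical may be quenched (hydrogen abstraction, or oxidation and elimination) or may add to the internal diene carbon faster than it closes the four-membered ring. The fallback sets out from 13 and returns at 14. The ring expansion alone is a known process. Run with bromine-atom transfer (fac-Ir(ppy)3, blue LEDs, CBrCl3 added slowly), it should stop at the ring-expanded tertiary bromide F1. Silver-assisted ionization (AgOTf, 2,6-di-tert-butyl-4-methylpyridine, CH2Cl2, −78 °C) should then let the silyl dienol ether be alkylated at its terminus by the tertiary cation (Reetz-type tert-alkylation of an enol silane). This closes the cyclobutane in a polar step and gives 14.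

Step 7. Chemoselectivity between the two acyl chlorides may be lost, and the ketene acetal may be C-acylated by the chlorooxalate. The fallback sets out from 8 and returns at 13, and separates the two acylations with a protecting group. Me3SiCl/Et3N should give the bis(trimethylsilyl) derivative F2. Oxalyl chloride with catalytic DMF converts only the silyl ester into the acid chloride, which with Et3N and 9 should give the cyclobutanone silyl ether F3. K2CO3/MeOH frees the cyclobutanone tertiary alcohol F4. Oxalyl chloride followed by N-hydroxyphthalimide/Et3N then gives 13.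

Step 4. The α-bromo ester may be deprotonated in competition, and the cis ring fusion may be lost through enolate equilibration. The fallback sets out from 3 and returns at 6. LDA (2.2 equiv) followed by tert-butyl 2-(trifluoromethylsulfonyloxy)propanoate should alkylate the α′ carbon intermolecularly, trans to the side chain, to give the trans keto ester F5. Re-enolization with LDA and kinetic protonation (2,6-di-tert-butylphenol, −78 °C) should invert that centre to the cis keto ester F6. CF3CO2H then cleaves the tert-butyl ester and lactonizes the hydroxy acid to 6.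

**Further compounds**
F1 | step 8 | ring-expanded tertiary bromide (cis-fused cycloheptanone, diethyl ketal, silyl dienol ether) | CC(C)[Si](OC1=CC(C)=C[C@H]2[C@@H]1C(C)(Br)C(OCC)(OCC)CC(=O)C2(C)C)(C(C)C)C(C)C
F2 | step 7 | bis(trimethylsilyl) derivative of 8 (silyl ester and tertiary silyl ether) | CC(C)[Si](OC1=CC(C)=C[C@@H]([C@@H]1C(C)C(=O)O[Si](C)(C)C)C(C)(C)O[Si](C)(C)C)(C(C)C)C(C)C
F3 | step 7 | cyclobutanone silyl ether | CC(C)[Si](OC1=CC(C)=C[C@@H]([C@@H]1C2(C)C(=O)CC2(OCC)OCC)C(C)(C)O[Si](C)(C)C)(C(C)C)C(C)C
F4 | step 7 | cyclobutanone tertiary alcohol | CC(C)[Si](OC1=CC(C)=C[C@@H]([C@@H]1C2(C)C(=O)CC2(OCC)OCC)C(C)(C)O)(C(C)C)C(C)C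
F5 | step 4 | trans keto ester, tert-butyl 2-[(1S,2S)-2-(2-hydroxypropan-2-yl)-4-methyl-6-oxocyclohex-4-en-1-yl]propanoate | O=C1C=C(C)C[C@@H]([C@H]1C(C)C(=O)OC(C)(C)C)C(C)(C)O
F6 | step 4 | cis keto ester, tert-butyl 2-[(1R,2S)-2-(2-hydroxypropan-2-yl)-4-methyl-6-oxocyclohex-4-en-1-yl]propanoate | O=C1C=C(C)C[C@@H]([C@@H]1C(C)C(=O)OC(C)(C)C)C(C)(C)O
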